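## Retrosynthetic overview

1. The spiro carbon is made last: target 28 ⇐ trione 13 (C17) + bromo-lactol 23 (C10 unit, silyl-protected). The two are joined by Knoevenagel condensation/conjugate reduction (first C–CH2 bond), then an epoxide-opening spirocyclisation (second C–CH2 bond), then desilylation.
2. Trione 13 ⇐ intramolecular Claisen closure of triketo ester 12 ⇐ two C-acylations of keto ester 7. The quaternary centre of 7 comes from a chiral-enamine prenylation of methyl 2-methylacetoacetate; the acyl group comes from (2R)-2-methylbutanoic acid.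
3. Lactol 23 ⇐ cyclopent-2-enone: enantioselective conjugate addition/formylation, bromo-etherification (C–O quaternary centre), hydrogenation (cis fusion), MeLi addition (tertiary carbinol), then ether → lactone → lactol.
4. Ring order: cyclopentane (bought) with a temporary oxabicycle; the cyclohexanetrione is built separately; the spiro-cyclohexane is closed last.

Assumption: (2R)-2-methylbutanoic acid is bought; the enantiomer of the valine auxiliary (step 3) and of the ferrocenyl diphosphine (step 8) is taken to be the one that gives the configuration drawn; the β-triketone is drawn in the enol form of the target SMILES.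

## Route

Step 1
Reactants: 1 methyl 3-oxobutanoate
Product: 2 methyl 2-methyl-3-oxobutanoate
Conditions: K2CO3, MeI, acetone, reflux
Reagents that add atoms: iodomethane, CI
Why: SN2 C-alkylation of the acetoacetate enolate installs the future ring methyl group; the product is racemic and its stereocentre is erased in step 2.

Step 2
Reactants: 2 methyl 2-methyl-3-oxobutanoate
Product: 3 methyl (2Z)-3-{[(2S)-1-tert-butoxy-3-methyl-1-oxobutan-2-yl]amino}-2-methylbut-2-enoate
Conditions: L-valine tert-butyl ester, BF3·OEt2 (cat.), benzene, 4 Å molecular sieves, reflux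
Reagents that add atoms: L-valine tert-butyl ester, CC(C)[C@H](N)C(=O)OC(C)(C)C
Why: Acid-catalysed enamine formation gives the hydrogen-bonded Z enamine that carries the chiral auxiliary.

Step 3
Reactants: 3 methyl (2Z)-3-{[(2S)-1-tert-butoxy-3-methyl-1-oxobutan-2-yl]amino}-2-methylbut-2-enoate; 4 1-bromo-3-methylbut-2-ene
Product: 7 methyl (2S)-2-acetyl-2,5-dimethylhex-4-enoate, via lithiated enamine 5 (not isolated), via ketimine 6 (not isolated)
Conditions: LiN(i-Pr)2, toluene, HMPA, −78 °C; then 4; then 10% aqueous citric acid, 23 °C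
Reagents that add atoms: water, O
Why: Asymmetric alkylation of the chelated lithio-enamine (chiral-enamine alkylation of an α-alkyl β-keto ester) sets the quaternary (S) centre by attack of prenyl bromide, and mild acid hydrolysis frees the ketone and the auxiliary.

Step 4
Reactants: 8 (2R)-2-methylbutanoic acid
Product: 9 1-[(2R)-2-methylbutanoyl]-1H-benzotriazole
Conditions: DCC, 1H-benzotriazole, CH2Cl2, 0 → 23 °C
Reagents that add atoms: 1H-benzotriazole, c1ccc2[nH]nnc2c1
Why: Carbodiimide-mediated acyl transfer gives a configurationally stable N-acylbenzotriazole acyl donor under non-basic conditions.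

Step 5
Reactants: 7 methyl (2S)-2-acetyl-2,5-dimethylhex-4-enoate; 9 1-[(2R)-2-methylbutanoyl]-1H-benzotriazole
Product: 10 methyl (2S,6R)-2,6-dimethyl-2-(3-methylbut-2-en-1-yl)-3,5-dioxooctanoate
Conditions: MgBr2·OEt2, i-Pr2NEt, CH2Cl2, 23 °C
Reagents that add atoms: none
Why: Soft enolisation of the only enolisable site (the acetyl CH3) and C-acylation (crossed Claisen) gives the β-diketone without touching either stereocentre.

Step 6
Reactants: 10 methyl (2S,6R)-2,6-dimethyl-2-(3-methylbut-2-en-1-yl)-3,5-dioxooctanoate; 11 acetyl chloride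
Product: 12 methyl (2S,6R)-4-acetyl-2,6-dimethyl-2-(3-methylbut-2-en-1-yl)-3,5-dioxooctanoate
Conditions: MgCl2, pyridine, CH2Cl2, 0 → 23 °C
Reagents that add atoms: none
Why: C-acylation of the magnesium chelate of the β-diketone at its central carbon gives the triacylmethane that holds all six ring carbons (C-4 is enolised, so no stereocentre is defined there).

Step 7
Reactants: 12 methyl (2S,6R)-4-acetyl-2,6-dimethyl-2-(3-methylbut-2-en-1-yl)-3,5-dioxooctanoate
Product: 13 (4S)-3-hydroxy-4-methyl-2-[(2R)-2-methylbutanoyl]-4-(3-methylbut-2-en-1-yl)cyclohex-2-ene-1,5-dione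
Conditions: LiN(i-Pr)2 (3.3 equiv), THF, −78 → 0 °C; then 1 M HCl
Reagents that add atoms: none
Why: Dieckmann-type (intramolecular Claisen) closure, in which the dianion formed at the acetyl CH3 attacks the methyl ester in a 6-exo mode and the acidic triketone product drives the reaction; no stereocentre is formed and the quaternary centre cannot epimerise.

Step 8
Reactants: 14 cyclopent-2-en-1-one; 15 prop-1-en-2-ylmagnesium bromide
Product: 17 (3S)-2-(hydroxymethylidene)-3-(prop-1-en-2-yl)cyclopentan-1-one, via magnesium enolate 16 (not isolated)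
Conditions: CuBr·SMe2 (5 mol %), (R)-1-[(Sp)-2-(diphenylphosphino)ferrocenyl]ethyldicyclohexylphosphine (6 mol %), t-BuOMe, −78 °C; then HCO2CH2CF3, −78 → 0 °C; aqueous NH4Cl
Reagents that add atoms: 2,2,2-trifluoroethyl formate, O=COCC(F)(F)F
Why: Copper-catalysed enantioselective conjugate addition sets the ring stereocentre under ligand control, and the regiodefined magnesium enolate is C-formylated (Claisen formylation) by the activated formate.

Step 9
Reactants: 17 (3S)-2-(hydroxymethylidene)-3-(prop-1-en-2-yl)cyclopentan-1-one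
Product: 18 (3R,3aR)-3-(bromomethyl)-3-methyl-3,3a,4,5-tetrahydro-6H-cyclopenta[c]furan-6-one
Conditions: NBS, NaHCO3, CH2Cl2, 0 °C
Reagents that add atoms: N-bromosuccinimide, O=C1CCC(=O)N1Br
Why: Bromo-enol-etherification (5-exo halocyclisation) in which the enol oxygen opens the bromonium ion at the tertiary carbon; the adjacent stereocentre places the larger CH2Br group on the convex face, cis to 3a-H (minor epimer removed by chromatography).

Step 10
Reactants: 18 (3R,3aR)-3-(bromomethyl)-3-methyl-3,3a,4,5-tetrahydro-6H-cyclopenta[c]furan-6-one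
Product: 19 (3R,3aR,6aS)-3-(bromomethyl)-3-methylhexahydro-6H-cyclopenta[c]furan-6-one
Conditions: H2 (1 atm), 5% Rh on Al2O3, EtOAc, 23 °C
Reagents that add atoms: none
Why: Heterogeneous hydrogenation of the enol-ether double bond delivers hydrogen cis to 3a-H, because only the cis-fused oxabicyclo[3.3.0]octane can form, and this fixes the third ring stereocentre.

Step 11
Reactants: 19 (3R,3aR,6aS)-3-(bromomethyl)-3-methylhexahydro-6H-cyclopenta[c]furan-6-one
Product: 20 (3R,3aR,6S,6aS)-3-(bromomethyl)-3,6-dimethylhexahydro-1H-cyclopenta[c]furan-6-ol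
Conditions: CeCl3, MeLi, THF, −78 °C; aqueous NH4Cl
Reagents that add atoms: methyllithium, [Li]C
Why: Organocerium 1,2-addition avoids enolisation and β-elimination and attacks the cis-fused bicyclic ketone from its convex face, so the tertiary hydroxyl ends up cis to both ring-fusion substituents.

Step 12
Reactants: 20 (3R,3aR,6S,6aS)-3-(bromomethyl)-3,6-dimethylhexahydro-1H-cyclopenta[c]furan-6-ol
Product: 21 (3R,3aR,6S,6aR)-3-(bromomethyl)-6-hydroxy-3,6-dimethylhexahydro-1H-cyclopenta[c]furan-1-one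
Conditions: RuCl3·xH2O (5 mol %), NaIO4, CCl4/MeCN/H2O, 23 °C
Reagents that add atoms: sodium periodate, [Na+].[O-]I(=O)(=O)=O
Why: RuO4 oxidation of the only O–CH2 group turns the cyclic ether into the γ-lactone and leaves the tertiary alcohol, the bromide and all stereocentres untouched.

Step 13
Reactants: 21 (3R,3aR,6S,6aR)-3-(bromomethyl)-6-hydroxy-3,6-dimethylhexahydro-1H-cyclopenta[c]furan-1-one
Product: 22 (3R,3aR,6S,6aR)-3-(bromomethyl)-3,6-dimethyl-6-[(triethylsilyl)oxy]hexahydro-1H-cyclopenta[c]furan-1-one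
Conditions: Et3SiOTf, 2,6-lutidine, CH2Cl2, −78 → 0 °C
Reagents that add atoms: triethylsilyl trifluoromethanesulfonate, CC[Si](CC)(CC)OS(=O)(=O)C(F)(F)F
Why: Silylation of the hindered tertiary alcohol with the silyl triflate protects it so that it cannot open the epoxide in step 16.

Step 14
Reactants: 22 (3R,3aR,6S,6aR)-3-(bromomethyl)-3,6-dimethyl-6-[(triethylsilyl)oxy]hexahydro-1H-cyclopenta[c]furan-1-one
Product: 23 (3R,3aR,6S,6aR)-3-(bromomethyl)-3,6-dimethyl-6-[(triethylsilyl)oxy]hexahydro-1H-cyclopenta[c]furan-1-ol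
Conditions: i-Bu2AlH, CH2Cl2, −78 °C; aqueous KNaC4H4O6
Reagents that add atoms: none
Why: Partial hydride reduction of the γ-lactone stops at the lactol (both anomers), a masked aldehyde whose cis ring fusion holds the α-stereocentre.

Step 15
Reactants: 13 (4S)-3-hydroxy-4-methyl-2-[(2R)-2-methylbutanoyl]-4-(3-methylbut-2-en-1-yl)cyclohex-2-ene-1,5-dione; 23 (3R,3aR,6S,6aR)-3-(bromomethyl)-3,6-dimethyl-6-[(triethylsilyl)oxy]hexahydro-1H-cyclopenta[c]furan-1-ol
Product: 25 (4S)-6-({(1R,2S,5R)-5-[(2R)-1-bromo-2-hydroxypropan-2-yl]-2-methyl-2-[(triethylsilyl)oxy]cyclopentyl}methyl)-3-hydroxy-4-methyl-2-[(2R)-2-methylbutanoyl]-4-(3-methylbut-2-en-1-yl)cyclohex-2-ene-1,5-dione, via alkylidene trione 24 (not isolated)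
Conditions: diethyl 2,6-dimethyl-1,4-dihydropyridine-3,5-dicarboxylate (Hantzsch ester), L-proline (20 mol %), CH2Cl2, 23 °C
Reagents that add atoms: none
Why: Knoevenagel condensation of the ring-opened hydroxy aldehyde with the acidic ring CH2 of 13, followed by in situ Hantzsch-ester conjugate reduction (organocatalytic reductive alkylation), joins the two fragments; no stereocentre is created and the aldehyde α-stereocentre is retained.

Step 16
Reactants: 25 (4S)-6-({(1R,2S,5R)-5-[(2R)-1-bromo-2-hydroxypropan-2-yl]-2-methyl-2-[(triethylsilyl)oxy]cyclopentyl}methyl)-3-hydroxy-4-methyl-2-[(2R)-2-methylbutanoyl]-4-(3-methylbut-2-en-1-yl)cyclohex-2-ene-1,5-dione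
Product: 27 triethylsilyl ether of 28 at the cyclopentane tertiary hydroxyl, via epoxide 26 (not isolated)
Conditions: LiOt-Bu (3.5 equiv), THF, 0 → 45 °C; aqueous NH4Cl
Reagents that add atoms: none
Why: The bromohydrin alkoxide closes the epoxide and the trione dianion opens it at the CH2 terminus (intramolecular C-alkylation; O-alkylation would need an eight-membered ring), with lithium bridging the epoxide oxygen and the enolate oxygen next to the quaternary carbon so that this carbonyl ends cis to the new tertiary hydroxyl, giving the (R) spiro centre with modest selectivity (minor epimer removed by chromatography).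

Step 17
Reactants: 27 triethylsilyl ether of 28 at the cyclopentane tertiary hydroxyl
Product: 28 CNP0236509.3
Conditions: HF·pyridine, THF, 0 → 23 °C
Reagents that add atoms: none
Why: Fluoride-mediated desilylation frees the tertiary alcohol without affecting the β-triketone, the prenyl group or any stereocentre.

## Compound list

1 | methyl 3-oxobutanoate | COC(=O)CC(C)=O | starting material
2 | methyl 2-methyl-3-oxobutanoate (racemic) | COC(=O)C(C)C(C)=O | intermediate
3 | methyl (2Z)-3-{[(2S)-1-tert-butoxy-3-methyl-1-oxobutan-2-yl]amino}-2-methylbut-2-enoate | COC(=O)/C(C)=C(C)\N[C@@H](C(C)C)C(=O)OC(C)(C)C | intermediate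
4 | 1-bromo-3-methylbut-2-ene | CC(C)=CCBr | starting material
5 | N-lithio derivative of 3 (lithiated enamine) | COC(=O)C(C)=C(C)N([Li])[C@@H](C(C)C)C(=O)OC(C)(C)C | intermediate
6 | methyl (2S)-3-{[(2S)-1-tert-butoxy-3-methyl-1-oxobutan-2-yl]imino}-2-methyl-2-(3-methylbut-2-en-1-yl)butanoate | COC(=O)[C@@](C)(CC=C(C)C)C(C)=N[C@@H](C(C)C)C(=O)OC(C)(C)C | intermediate
7 | methyl (2S)-2-acetyl-2,5-dimethylhex-4-enoate | COC(=O)[C@@](C)(CC=C(C)C)C(C)=O | intermediate
8 | (2R)-2-methylbutanoic acid | CC[C@@H](C)C(=O)O | starting material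
9 | 1-[(2R)-2-methylbutanoyl]-1H-benzotriazole | CC[C@@H](C)C(=O)n1nnc2ccccc12 | intermediate
10 | methyl (2S,6R)-2,6-dimethyl-2-(3-methylbut-2-en-1-yl)-3,5-dioxooctanoate | COC(=O)[C@@](C)(CC=C(C)C)C(=O)CC(=O)[C@H](C)CC | intermediate
11 | acetyl chloride | CC(Cl)=O | starting material
12 | methyl (2S,6R)-4-acetyl-2,6-dimethyl-2-(3-methylbut-2-en-1-yl)-3,5-dioxooctanoate (C-4 enolised) | COC(=O)[C@@](C)(CC=C(C)C)C(=O)C(C(C)=O)C(=O)[C@H](C)CC | intermediate
13 | (4S)-3-hydroxy-4-methyl-2-[(2R)-2-methylbutanoyl]-4-(3-methylbut-2-en-1-yl)cyclohex-2-ene-1,5-dione | CC[C@@H](C)C(=O)C1=C(O)[C@](C)(CC=C(C)C)C(=O)CC1=O | intermediate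
14 | cyclopent-2-en-1-one | O=C1C=CCC1 | starting material
15 | prop-1-en-2-ylmagnesium bromide | CC(=C)[Mg]Br | starting material
16 | bromomagnesium (3R)-3-(prop-1-en-2-yl)cyclopent-1-en-1-olate | Br[Mg]OC1=C[C@@H](CC1)C(C)=C | intermediate
17 | (3S)-2-(hydroxymethylidene)-3-(prop-1-en-2-yl)cyclopentan-1-one | OC=C1[C@@H](CCC1=O)C(C)=C | intermediate
18 | (3R,3aR)-3-(bromomethyl)-3-methyl-3,3a,4,5-tetrahydro-6H-cyclopenta[c]furan-6-one | O1C=C2[C@@H](CCC2=O)[C@]1(C)CBr | intermediate
19 | (3R,3aR,6aS)-3-(bromomethyl)-3-methylhexahydro-6H-cyclopenta[c]furan-6-one (cis-fused) | O1C[C@@H]2[C@@H](CCC2=O)[C@]1(C)CBr | intermediate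
20 | (3R,3aR,6S,6aS)-3-(bromomethyl)-3,6-dimethylhexahydro-1H-cyclopenta[c]furan-6-ol | O1C[C@@H]2[C@@H](CC[C@]2(C)O)[C@]1(C)CBr | intermediate
21 | (3R,3aR,6S,6aR)-3-(bromomethyl)-6-hydroxy-3,6-dimethylhexahydro-1H-cyclopenta[c]furan-1-one | O=C1[C@@H]2[C@@H](CC[C@]2(C)O)[C@@](C)(O1)CBr | intermediate
22 | (3R,3aR,6S,6aR)-3-(bromomethyl)-3,6-dimethyl-6-[(triethylsilyl)oxy]hexahydro-1H-cyclopenta[c]furan-1-one | O=C1[C@@H]2[C@@H](CC[C@]2(C)O[Si](CC)(CC)CC)[C@@](C)(O1)CBr | intermediate
23 | (3R,3aR,6S,6aR)-3-(bromomethyl)-3,6-dimethyl-6-[(triethylsilyl)oxy]hexahydro-1H-cyclopenta[c]furan-1-ol (both anomers) | OC1[C@@H]2[C@@H](CC[C@]2(C)O[Si](CC)(CC)CC)[C@@](C)(O1)CBr | intermediate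
24 | (4S)-6-({(1R,2S,5R)-5-[(2R)-1-bromo-2-hydroxypropan-2-yl]-2-methyl-2-[(triethylsilyl)oxy]cyclopentyl}methylidene)-3-hydroxy-4-methyl-2-[(2R)-2-methylbutanoyl]-4-(3-methylbut-2-en-1-yl)cyclohex-2-ene-1,5-dione | CC[C@@H](C)C(=O)C1=C(O)[C@](C)(CC=C(C)C)C(=O)C(=C[C@@H]2[C@@H](CC[C@]2(C)O[Si](CC)(CC)CC)[C@@](C)(O)CBr)C1=O | intermediate
25 | (4S)-6-({(1R,2S,5R)-5-[(2R)-1-bromo-2-hydroxypropan-2-yl]-2-methyl-2-[(triethylsilyl)oxy]cyclopentyl}methyl)-3-hydroxy-4-methyl-2-[(2R)-2-methylbutanoyl]-4-(3-methylbut-2-en-1-yl)cyclohex-2-ene-1,5-dione | CC[C@@H](C)C(=O)C1=C(O)[C@](C)(CC=C(C)C)C(=O)C(C[C@@H]2[C@@H](CC[C@]2(C)O[Si](CC)(CC)CC)[C@@](C)(O)CBr)C1=O | intermediate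
26 | (4S)-3-hydroxy-4-methyl-6-({(1R,2S,5R)-2-methyl-5-[(2R)-2-methyloxiran-2-yl]-2-[(triethylsilyl)oxy]cyclopentyl}methyl)-2-[(2R)-2-methylbutanoyl]-4-(3-methylbut-2-en-1-yl)cyclohex-2-ene-1,5-dione | CC[C@@H](C)C(=O)C1=C(O)[C@](C)(CC=C(C)C)C(=O)C(C[C@@H]2[C@@H](CC[C@]2(C)O[Si](CC)(CC)CC)[C@@]3(C)OC3)C1=O | intermediate
27 | triethylsilyl ether of 28 at the cyclopentane tertiary hydroxyl | CC[C@@H](C)C(=O)C1=C(O)[C@](C)(CC=C(C)C)C(=O)[C@]2(C[C@@H]3[C@@H](CC[C@]3(C)O[Si](CC)(CC)CC)[C@@](C)(O)C2)C1=O | intermediate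
28 | CNP0236509.3 (spiro-fused acylcyclohexenedione / cis-octahydroindene diol) | CC[C@@H](C)C(=O)C1=C(O)[C@](C)(CC=C(C)C)C(=O)[C@]2(C[C@@H]3[C@@H](CC[C@]3(C)O)[C@@](C)(O)C2)C1=O | target

## Step count and weak points

Total step count: 17. Longest linear sequence: 10 steps (steps 8–17); the other main branch is steps 1–3 and 5–7, with step 4 as a one-step side branch.

Step 8 is the first weak point: the enantioselectivity with an alkenyl Grignard reagent and the trapping of the magnesium enolate by the formate are both uncertain. The fallback replaces asymmetric catalysis by resolution and sets out from 14 and 15. The same addition and formylation run with CuI alone give racemic 2-(hydroxymethylidene)-3-(prop-1-en-2-yl)cyclopentan-1-one F1. Condensation with (1S)-1-phenylethan-1-amine in toluene gives diastereomeric enaminones, from which (3S)-2-({[(1S)-1-phenylethyl]amino}methylidene)-3-(prop-1-en-2-yl)cyclopentan-1-one F2 is separated by crystallisation or chromatography. Hydrolysis with aqueous oxalic acid in THF comes back to the route at 17.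

Step 7 is the second weak point: the methyl-ketone dianion may O-acylate to an enol lactone, or the wrong α-position may be deprotonated. The fallback closes the ring through a doubly activated methylene under mild base and sets out from 10. C-acylation with methyl 3-chloro-3-oxopropanoate (MgCl2, pyridine) gives dimethyl (2S)-2-methyl-4-[(2R)-2-methylbutanoyl]-2-(3-methylbut-2-en-1-yl)-3,5-dioxoheptanedioate F3. NaH in THF effects the Dieckmann closure to methyl (3S)-4-hydroxy-3-methyl-5-[(2R)-2-methylbutanoyl]-3-(3-methylbut-2-en-1-yl)-2,6-dioxocyclohex-4-ene-1-carboxylate F4. Krapcho demethoxycarbonylation (LiCl, wet DMSO, 120 °C) comes back to the route at 13.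

Step 16 is the third weak point: a hindered, stabilised tertiary carbon nucleophile must open an epoxide to form a quaternary centre, and the spiro selectivity rests only on lithium chelation.

Further compounds

F1 | step 8 | racemic 2-(hydroxymethylidene)-3-(prop-1-en-2-yl)cyclopentan-1-one | OC=C1C(CCC1=O)C(C)=C
F2 | step 8 | (3S)-2-({[(1S)-1-phenylethyl]amino}methylidene)-3-(prop-1-en-2-yl)cyclopentan-1-one | C[C@H](NC=C1[C@@H](CCC1=O)C(C)=C)c1ccccc1
F3 | step 7 | dimethyl (2S)-2-methyl-4-[(2R)-2-methylbutanoyl]-2-(3-methylbut-2-en-1-yl)-3,5-dioxoheptanedioate | COC(=O)CC(=O)C(C(=O)[C@H](C)CC)C(=O)[C@](C)(CC=C(C)C)C(=O)OC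
F4 | step 7 | methyl (3S)-4-hydroxy-3-methyl-5-[(2R)-2-methylbutanoyl]-3-(3-methylbut-2-en-1-yl)-2,6-dioxocyclohex-4-ene-1-carboxylate | CC[C@@H](C)C(=O)C1=C(O)[C@](C)(CC=C(C)C)C(=O)C(C(=O)OC)C1=O
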